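**Retrosynthetic overview**
1. Punaglandin 8 (21) ⇐ TMS removal ⇐ one Lindlar reduction that makes both Z-alkenes from a diyne ⇐ acetylation of the C7 carbinol 18.
2. C7–C8 bond: anti-selective boron aldol of chlorocyclopentenone 10 with ynal 15 (two steps from hex-5-ynoic acid 11).
3. The only ring construction is four- to five-membered: reductive one-carbon ring expansion (1,2-acyl shift) of the α-trichloromethyl cyclobutanone 8 gives 10; the CCl3 carbon becomes C10 with its chlorine.
4. 8 ⇐ radical trichloromethylation of cyclobutenyl enol ether 6 ⇐ acetylide alkylation of 3 with 1-iodopentane (4).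
5. C12 stereocentre: catalytic asymmetric propargylation of 3-ethoxycyclobut-2-enone (1) with propargyl bromide (2).

Assumption: prostaglandin numbering (C1–C20) is used in the comments; 1, 2, 4 and 11 are taken as purchasable; the antipode of the chromium ligand that gives the (S)-carbinol is fixed in a first screening run.

**Step 1**
Reactants: 1 3-ethoxycyclobut-2-en-1-one; 2 propargyl bromide (3-bromoprop-1-yne)
Product: 3 (S)-[3-ethoxy-1-(prop-2-yn-1-yl)cyclobut-2-en-1-yl]oxy-trimethylsilane
Conditions: CrCl3·3THF (10 mol %), chiral oxazoline–prolinamide ligand (12 mol %), Et3N (0.5 equiv), Mn powder, TMSCl, THF, 0 °C; chromatography on Et3N-deactivated silica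
Reagents that add atoms: chlorotrimethylsilane C[Si](C)(C)Cl
Why: Catalytic asymmetric Nozaki–Hiyama–Kishi (Barbier-type) propargylation: the allenyl–Cr(III) species adds SE2′ to the strained ketone to give the homopropargylic carbinol, the ligand-bound chromium discriminates the carbonyl faces flanked by the planar CH= and the CH2 group and so sets C12 as (S), and in-situ O-silylation by TMSCl turns the catalyst over and never leaves a free cyclobutenyl alkoxide that could ring-open.

**Step 2**
Reactants: 3 (S)-[3-ethoxy-1-(prop-2-yn-1-yl)cyclobut-2-en-1-yl]oxy-trimethylsilane; 4 1-iodopentane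
Product: 6 (S)-[3-ethoxy-1-(oct-2-yn-1-yl)cyclobut-2-en-1-yl]oxy-trimethylsilane, via lithium acetylide 5 (not isolated)
Conditions: n-BuLi (1.05 equiv), THF, −78 °C; then n-C5H11I, DMPU, −78 °C → rt
Reagents that add atoms: none
Why: Lithium acetylide alkylation (SN2) with the primary iodide in THF/DMPU installs C16–C20, the neutral silyl ether and enol ether being inert to n-BuLi at −78 °C and C12 untouched.

**Step 3**
Reactants: 6 (S)-[3-ethoxy-1-(oct-2-yn-1-yl)cyclobut-2-en-1-yl]oxy-trimethylsilane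
Product: 8 (3S)-3-(oct-2-yn-1-yl)-2-(trichloromethyl)-3-(trimethylsilyloxy)cyclobutan-1-one (both C2 epimers), via ethyl hemiketal 7 (not isolated)
Conditions: BrCCl3 (1.5 equiv), Ru(bpy)3Cl2 (1 mol %), NaHCO3, MeCN/H2O (10:1), blue LEDs, 0–10 °C; used without heating or amine base
Reagents that add atoms: bromotrichloromethane ClC(Cl)(Cl)Br; water O
Why: Kharasch-type radical addition with radical–polar crossover: photogenerated electrophilic •CCl3 adds to the nucleophilic enol-ether β-carbon (C11), the α-ethoxy radical is oxidised to the oxocarbenium ion and water unmasks the C9 ketone via hemiketal 7, while the isolated alkyne reacts far more slowly and the uncontrolled C11 centre is erased in step 4.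

**Step 4**
Reactants: 8 (3S)-3-(oct-2-yn-1-yl)-2-(trichloromethyl)-3-(trimethylsilyloxy)cyclobutan-1-one
Product: 10 (S)-2-chloro-4-(oct-2-yn-1-yl)-4-(trimethylsilyloxy)cyclopent-2-en-1-one, via samarium cyclopropanolate 9 (not isolated)
Conditions: SmI2 (2.2 equiv, 0.1 M in THF), 8 added slowly at −78 °C, then → −20 °C; aq. NaHCO3
Reagents that add atoms: none
Why: Proposed new method: a reductive 1,2-acyl-shift ring expansion in which two SmI2 reduce one C–Cl bond of the CCl3 group to a dichloro-organosamarium (the short-lived radical is reduced faster than it can fragment the four-membered ring), this carbanion adds 3-exo to the strained cyclobutanone carbonyl (Barbier), and the dichlorocyclopropanolate 9 then fragments heterolytically (the alkoxide pushes, the old C9–C11 bond breaks, chloride leaves C10), so that C9 has moved from C11 to C10 and the ring has grown to the 2-chloro-enone with loss of about 20 kcal/mol of strain and without touching C12; the closest known chemistry is the Dowd–Beckwith ring expansion of α-halomethyl ketones including its SmI2 variants, SmI2 cyclopropanol formation from β-halo ketones and the zinc-carbenoid chain extension of β-keto esters.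

**Step 5**
Reactants: 11 hex-5-ynoic acid
Product: 14 7-oxohept-5-ynoic acid, via dilithio salt 12 (not isolated), via lithium hemiaminal salt 13 (not isolated)
Conditions: n-BuLi (2.1 equiv), THF, −78 → −40 °C; DMF, −78 → 0 °C; reverse quench into aq. KH2PO4
Reagents that add atoms: N,N-dimethylformamide CN(C)C=O
Why: Formylation of a lithium acetylide with DMF: two equivalents of n-BuLi give the carboxylate/acetylide dianion, only the acetylide adds to DMF, and the reverse quench into phosphate buffer collapses the hemiaminal to the ynal without amine conjugate addition.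

**Step 6**
Reactants: 14 7-oxohept-5-ynoic acid
Product: 15 methyl 7-oxohept-5-ynoate
Conditions: TMSCHN2 (1.05 equiv, dropwise to end point), MeOH/toluene, 0 °C
Reagents that add atoms: trimethylsilyldiazomethane C[Si](C)(C)C=[N+]=[N-]
Why: Methyl ester formation with TMS-diazomethane: proton transfer from the acid and O-methylation are much faster at 0 °C than dipolar cycloaddition of the reagent to the ynal when it is titrated to the end point.

**Step 7**
Reactants: 10 (S)-2-chloro-4-(oct-2-yn-1-yl)-4-(trimethylsilyloxy)cyclopent-2-en-1-one; 15 methyl 7-oxohept-5-ynoate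
Product: 18 methyl (7R)-7-[(1R,2S)-4-chloro-2-(oct-2-yn-1-yl)-5-oxo-2-(trimethylsilyloxy)cyclopent-3-en-1-yl]-7-hydroxyhept-5-ynoate, via dienol borinate 16 (not isolated), via boron aldolate 17 (not isolated)
Conditions: Cy2BCl, Et3N, Et2O, −78 → 0 °C; 15, −78 → −20 °C; MeOH, pH 7 buffer, 30 % H2O2, 0 °C
Reagents that add atoms: none
Why: Boron-mediated aldol addition: soft enolisation at C8 (the only enolisable position) gives the ring-locked (E)-dienol borinate 16, whose closed Zimmerman–Traxler chair delivers the anti aldol (C7), and the aldehyde adds to the 5-silyloxycyclopentadiene-type dienolate on the face syn to oxygen and away from the CH2 branch of the octynyl chain, which places the new chain at C8 trans to that chain (C8 R).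

**Step 8**
Reactants: 18 methyl (7R)-7-[(1R,2S)-4-chloro-2-(oct-2-yn-1-yl)-5-oxo-2-(trimethylsilyloxy)cyclopent-3-en-1-yl]-7-hydroxyhept-5-ynoate
Product: 19 methyl (7R)-7-(acetyloxy)-7-[(1R,2S)-4-chloro-2-(oct-2-yn-1-yl)-5-oxo-2-(trimethylsilyloxy)cyclopent-3-en-1-yl]hept-5-ynoate
Conditions: Ac2O, pyridine, DMAP (2 mol %), CH2Cl2, −20 → 0 °C
Reagents that add atoms: acetic anhydride CC(=O)OC(C)=O
Why: DMAP-catalysed O-acetylation of the secondary propargylic alcohol, run cold and briefly so that the β-acetoxy ketone does not undergo E1cB elimination and C8 does not epimerise, the tertiary oxygen staying silylated.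

**Step 9**
Reactants: 19 methyl (7R)-7-(acetyloxy)-7-[(1R,2S)-4-chloro-2-(oct-2-yn-1-yl)-5-oxo-2-(trimethylsilyloxy)cyclopent-3-en-1-yl]hept-5-ynoate
Product: 20 methyl (5Z,7S)-7-(acetyloxy)-7-[(1R,2S)-4-chloro-2-[(2Z)-oct-2-en-1-yl]-5-oxo-2-(trimethylsilyloxy)cyclopent-3-en-1-yl]hept-5-enoate
Conditions: H2 (1 atm), Lindlar catalyst (Pd/CaCO3/Pb), quinoline, EtOAc, 0 °C → rt, stopped at 2.0 equiv H2
Reagents that add atoms: none
Why: Lindlar semihydrogenation adds H2 syn on the poisoned palladium surface to both internal alkynes and so gives the (5Z) and (14Z) alkenes in one operation, the hindered chloro-enone and the allylic acetate being left alone when uptake is stopped at two equivalents.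

**Step 10**
Reactants: 20 methyl (5Z,7S)-7-(acetyloxy)-7-[(1R,2S)-4-chloro-2-[(2Z)-oct-2-en-1-yl]-5-oxo-2-(trimethylsilyloxy)cyclopent-3-en-1-yl]hept-5-enoate
Product: 21 punaglandin 8, methyl (5Z,7S)-7-(acetyloxy)-7-[(1R,2S)-4-chloro-2-hydroxy-2-[(2Z)-oct-2-en-1-yl]-5-oxocyclopent-3-en-1-yl]hept-5-enoate
Conditions: HF·pyridine, THF, 0 °C
Reagents that add atoms: none
Why: Fluoride-driven cleavage of the tertiary trimethylsilyl ether under weakly acidic conditions frees the C12 hydroxyl without the base that would eliminate the C7 acetate or epimerise C8.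

**Compound list**
1 | 3-ethoxycyclobut-2-en-1-one | CCOC1=CC(=O)C1 | starting material
2 | propargyl bromide (3-bromoprop-1-yne) | C#CCBr | starting material
3 | (S)-[3-ethoxy-1-(prop-2-yn-1-yl)cyclobut-2-en-1-yl]oxy-trimethylsilane | C#CC[C@@]1(O[Si](C)(C)C)C=C(OCC)C1 | intermediate
4 | 1-iodopentane | CCCCCI | starting material
5 | lithium acetylide of 3 (formed in the flask) | [Li+].[C-]#CC[C@@]1(O[Si](C)(C)C)C=C(OCC)C1 | intermediate
6 | (S)-[3-ethoxy-1-(oct-2-yn-1-yl)cyclobut-2-en-1-yl]oxy-trimethylsilane | CCCCCC#CC[C@@]1(O[Si](C)(C)C)C=C(OCC)C1 | intermediate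
7 | (3S)-1-ethoxy-3-(oct-2-yn-1-yl)-2-(trichloromethyl)-3-(trimethylsilyloxy)cyclobutan-1-ol, ethyl hemiketal (formed in the flask) | CCCCCC#CC[C@@]1(O[Si](C)(C)C)C(C(Cl)(Cl)Cl)C(O)(OCC)C1 | intermediate
8 | (3S)-3-(oct-2-yn-1-yl)-2-(trichloromethyl)-3-(trimethylsilyloxy)cyclobutan-1-one (C2 epimers) | CCCCCC#CC[C@@]1(O[Si](C)(C)C)C(C(Cl)(Cl)Cl)C(=O)C1 | intermediate
9 | diiodosamarium(III) (3S)-5,5-dichloro-3-(oct-2-yn-1-yl)-3-(trimethylsilyloxy)bicyclo[2.1.0]pentan-1-olate (formed in the flask) | CCCCCC#CC[C@@]1(O[Si](C)(C)C)C2C(Cl)(Cl)C2(O[Sm](I)I)C1 | intermediate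
10 | (S)-2-chloro-4-(oct-2-yn-1-yl)-4-(trimethylsilyloxy)cyclopent-2-en-1-one | CCCCCC#CC[C@@]1(O[Si](C)(C)C)C=C(Cl)C(=O)C1 | intermediate
11 | hex-5-ynoic acid | C#CCCCC(=O)O | starting material
12 | lithium 6-lithiohex-5-ynoate (formed in the flask) | [Li+].[Li+].[C-]#CCCCC(=O)[O-] | intermediate
13 | dilithium 7-(dimethylamino)-7-oxidohept-5-ynoate (formed in the flask) | [Li+].[Li+].CN(C)C([O-])C#CCCCC(=O)[O-] | intermediate
14 | 7-oxohept-5-ynoic acid | O=CC#CCCCC(=O)O | intermediate
15 | methyl 7-oxohept-5-ynoate | COC(=O)CCCC#CC=O | intermediate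
16 | (S)-[5-chloro-3-(oct-2-yn-1-yl)-3-(trimethylsilyloxy)cyclopenta-1,4-dien-1-yl]oxy-dicyclohexylborane (formed in the flask) | CCCCCC#CC[C@@]1(O[Si](C)(C)C)C=C(Cl)C(OB(C2CCCCC2)C2CCCCC2)=C1 | intermediate
17 | O-dicyclohexylboryl derivative of 18 (formed in the flask) | CCCCCC#CC[C@@]1(O[Si](C)(C)C)C=C(Cl)C(=O)[C@@H]1[C@H](C#CCCCC(=O)OC)OB(C2CCCCC2)C2CCCCC2 | intermediate
18 | methyl (7R)-7-[(1R,2S)-4-chloro-2-(oct-2-yn-1-yl)-5-oxo-2-(trimethylsilyloxy)cyclopent-3-en-1-yl]-7-hydroxyhept-5-ynoate | CCCCCC#CC[C@@]1(O[Si](C)(C)C)C=C(Cl)C(=O)[C@@H]1[C@H](C#CCCCC(=O)OC)O | intermediate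
19 | methyl (7R)-7-(acetyloxy)-7-[(1R,2S)-4-chloro-2-(oct-2-yn-1-yl)-5-oxo-2-(trimethylsilyloxy)cyclopent-3-en-1-yl]hept-5-ynoate | CCCCCC#CC[C@@]1(O[Si](C)(C)C)C=C(Cl)C(=O)[C@@H]1[C@H](C#CCCCC(=O)OC)OC(C)=O | intermediate
20 | methyl (5Z,7S)-7-(acetyloxy)-7-[(1R,2S)-4-chloro-2-[(2Z)-oct-2-en-1-yl]-5-oxo-2-(trimethylsilyloxy)cyclopent-3-en-1-yl]hept-5-enoate | CCCCC/C=C\C[C@@]1(O[Si](C)(C)C)C=C(Cl)C(=O)[C@@H]1[C@H](/C=C\CCCC(=O)OC)OC(C)=O | intermediate
21 | punaglandin 8, methyl (5Z,7S)-7-(acetyloxy)-7-[(1R,2S)-4-chloro-2-hydroxy-2-[(2Z)-oct-2-en-1-yl]-5-oxocyclopent-3-en-1-yl]hept-5-enoate | CCCCC/C=C\C[C@@]1(O)C=C(Cl)C(=O)[C@@H]1[C@H](/C=C\CCCC(=O)OC)OC(C)=O | target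

**Step count**
Total steps: 10. Longest linear sequence: 8 (steps 1, 2, 3, 4, 7, 8, 9, 10); steps 5 and 6 make the side-chain aldehyde.

**Three steps most likely to fail, with fallbacks**

Step 1. Rate and enantioselectivity of the chromium-catalysed propargylation are untested on this small vinylogous-ester ketone, whose two flanks differ only as CH= and CH2. The fallback sets out from 1 and 2 and comes back at 3. A zinc Barbier addition (Zn dust, THF/sat. aq. NH4Cl, 0 °C) gives racemic 3-ethoxy-1-(prop-2-yn-1-yl)cyclobut-2-en-1-ol F1. Preparative chiral SFC (amylose phase, CO2/MeOH with 0.1 % Et3N) then gives (S)-3-ethoxy-1-(prop-2-yn-1-yl)cyclobut-2-en-1-ol F2, which is silylated (TMSCl, imidazole, DMF, 0 °C) to 3.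

Step 4 (the new ring expansion). The dichloro-organosamarium may α-eliminate to a chlorovinyl by-product, 10 may be over-reduced, or Sm(III) may open the 3-silyloxycyclobutanone. The fallback uses known chemistry, sets out from 6 and comes back at 10, by-passing 8. Dichlorocarbene (CHCl3, KOt-Bu, pentane, −30 °C) adds to the enol-ether double bond of 6 to give (3S)-5,5-dichloro-1-ethoxy-3-(oct-2-yn-1-yl)-3-(trimethylsilyloxy)bicyclo[2.1.0]pentane F3. This is not purified and opens on warming in MeCN/H2O over NaHCO3 to 10, the established dihalocarbene ring enlargement of cyclic enol ethers to 2-halo-enones.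

Step 7. The slim alkynyl aldehyde may give poor C7 control in the chair transition state, and the facial preference at C8 rests on analogy. The fallback sets out from 10 and 15 and comes back at 20. Aldehyde 15 is first semihydrogenated (Lindlar, quinoline, EtOAc, 0 °C) to methyl (5Z)-7-oxohept-5-enoate F4, which is used at once. The same enol borinate 16 adds to F4 to give the O-dicyclohexylboryl aldolate F5 and, after the same oxidative work-up, methyl (5Z,7S)-7-[(1R,2S)-4-chloro-2-(oct-2-yn-1-yl)-5-oxo-2-(trimethylsilyloxy)cyclopent-3-en-1-yl]-7-hydroxyhept-5-enoate F6; the bulkier cis-alkenyl group enforces the chair. Acetylation (Ac2O, pyridine, −20 °C) gives methyl (5Z,7S)-7-(acetyloxy)-7-[(1R,2S)-4-chloro-2-(oct-2-yn-1-yl)-5-oxo-2-(trimethylsilyloxy)cyclopent-3-en-1-yl]hept-5-enoate F7, and Lindlar reduction of the one remaining alkyne gives 20.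

**Further compounds**
F1 | step 1 | rac-3-ethoxy-1-(prop-2-yn-1-yl)cyclobut-2-en-1-ol | C#CCC1(O)C=C(OCC)C1
F2 | step 1 | (S)-3-ethoxy-1-(prop-2-yn-1-yl)cyclobut-2-en-1-ol | C#CC[C@@]1(O)C=C(OCC)C1
F3 | step 4 | (3S)-5,5-dichloro-1-ethoxy-3-(oct-2-yn-1-yl)-3-(trimethylsilyloxy)bicyclo[2.1.0]pentane | CCCCCC#CC[C@@]1(O[Si](C)(C)C)C2C(Cl)(Cl)C2(OCC)C1
F4 | step 7 | methyl (5Z)-7-oxohept-5-enoate | COC(=O)CCC/C=C\C=O
F5 | step 7 | O-dicyclohexylboryl derivative of F6 | CCCCCC#CC[C@@]1(O[Si](C)(C)C)C=C(Cl)C(=O)[C@@H]1[C@H](/C=C\CCCC(=O)OC)OB(C2CCCCC2)C2CCCCC2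
F6 | step 7 | methyl (5Z,7S)-7-[(1R,2S)-4-chloro-2-(oct-2-yn-1-yl)-5-oxo-2-(trimethylsilyloxy)cyclopent-3-en-1-yl]-7-hydroxyhept-5-enoate | CCCCCC#CC[C@@]1(O[Si](C)(C)C)C=C(Cl)C(=O)[C@@H]1[C@H](/C=C\CCCC(=O)OC)O
F7 | step 7 | methyl (5Z,7S)-7-(acetyloxy)-7-[(1R,2S)-4-chloro-2-(oct-2-yn-1-yl)-5-oxo-2-(trimethylsilyloxy)cyclopent-3-en-1-yl]hept-5-enoate | CCCCCC#CC[C@@]1(O[Si](C)(C)C)C=C(Cl)C(=O)[C@@H]1[C@H](/C=C\CCCC(=O)OC)OC(C)=O
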